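The single product is the gate to the double and triple products, and the substrate reaches it through a coupling that competes with self-condensation.

    coupling partner + single product → double product + by-product (k1 = 5.4 × 10⁻⁵ M⁻¹ s⁻¹)
    coupling partner + double product → triple product + by-product (k2 = 2.0 × 10⁻⁴ M⁻¹ s⁻¹)
    substrate + coupling partner → single product + by-product (k3 = 1.4 × 10⁻⁴ M⁻¹ s⁻¹)
    2 substrate → self-condensation product (k4 = 9.7 × 10⁻⁵ M⁻¹ s⁻¹)
    crystals ⇌ single product, rate k5*(cs5 - [single product]) while solid is left; crystals form when [single product] > cs5 (cs5 = 4.9 mM, k5 = 3.1 × 10⁻⁴ s⁻¹)
    single product ⇌ isomer of the product (K6 = 6.5, k6 = 1.5 × 10⁻⁵ s⁻¹)

- delta: substrate 0.050 M; coupling partner 1.20 equiv; time 30 d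
- zeta: substrate 0.050 M; coupling partner 2.40 equiv; time 30 d

- which of these there is most of at the end, counted by the substrate in it, delta (triple product / double product / isomer of the product / single product)
- which of these there is most of at the end, counted by the substrate in it, zeta (triple product / double product / isomer of the product / single product)
- amount of the one of these that there is most of at the end, in percent of the substrate charged, delta
- amount of the one of these that there is most of at the end, in percent of the substrate charged, zeta

- percentages count the substrate that a species holds: one self-condensation product counts as two
- single product is meant together with its crystals
- where a step has two of a species, its rate is k times that concentration squared, and two are used at each turn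
- solid, in amounts per volume of the solution: crystals
- run time (delta): 30 d

For delta, 0.866 is the selectivity factor ρ, the rate at which the coupling uses substrate over the rate at which self-condensation uses it at the start. That is the coupling constant times c(coupling partner), over 2 times the self-condensation constant times c(substrate). So in delta self-condensation leads at the start, yet I reckon that coupling takes 66.5 % of the substrate, more than an even share.

The two numbers fit once the ratio is allowed to move. Self-condensation goes with the square of c(substrate) and the coupling with its first power, so the ratio grows as substrate falls. Treating c(coupling partner) as constant, a pseudo-first-order view, and integrating down to no substrate gives a coupled share of ρ·ln(1 + 1/ρ). The symmetric case, ρ = 1, is my zero: it gives 69.3 %, not an even split. Zeta has 1.73, so its share is 78.9 %. The coupling partner does not stay at its charge, so I hold both shares as upper figures, a roof over the asked products together. I do not reckon how they divide beneath it.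

The forecast names isomer of the product at 34.5 % for delta and triple product at 48 % for zeta, reasoning “so isomer is a reservoir”.

The flask gives isomer of the product at 36.4 % in delta and triple product at 45.7 % in zeta, and the asked products together hold 61.1 % and 76.7 %, under roofs of 66.5 % and 78.9 %. In delta, self-condensation ran early, with 99.5 % of its turnover up to the asked time done by 6.00 d. Then, with substrate down to 0.379 % at 15.0 d, the isomer of the product fell from 40.8 % at that time to 36.4 % at 30.0 d, while triple product rose from 12.2 % to 17.8 %. In the neighbour of delta with 2.00 equiv of coupling partner, ρ is 1.44, the roof is 75.9 %, and the asked products hold 73.1 %.

Its constants belong to no real substance, and the outcome is calculated.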